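**The decision.** If the dawn flask was to be charged like the noon flask, with 120 mM Xa and 2.40 mM Xc, I had to decide whether leaving it for 72 min was worth anything. The noon run had stood at 37.8 mM Xp at 13 min and at 40.3 mM at 18 min.

| flask | Xa | Xc | time |
|---|---|---|---|
| noon | 120 mM | 2.40 mM |  |
| dusk | 60.0 mM | 2.40 mM |  |
| summer | 120 mM | 1.20 mM |  |
| winter | 60.0 mM | 2.40 mM |  |
| dawn | 120 mM | 2.40 mM | 72 min |

| run | time / min | [Xp] / mM |
|---|---|---|
| noon run | 1.0 | 8.6 |
| noon run | 3.1 | 19.7 |
| noon run | 5.9 | 29.4 |
| noon run | 9.4 | 35.7 |
| noon run | 13 | 37.8 |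
| noon run | 18 | 40.3 |
| dusk run | 1.0 | 4.1 |
| dusk run | 3.1 | 9.7 |
| dusk run | 5.9 | 14.8 |
| dusk run | 9.4 | 18.3 |
| dusk run | 13 | 19.5 |
| dusk run | 18 | 19.8 |
| summer run | 1.0 | 4.5 |
| summer run | 3.1 | 10.5 |
| summer run | 5.9 | 16.0 |
| summer run | 9.4 | 19.4 |
| summer run | 13 | 21.0 |
| summer run | 18 | 21.8 |
| winter run | 1.0 | 4.2 |
| winter run | 3.1 | 10.0 |
| winter run | 5.9 | 15.1 |
| winter run | 9.4 | 17.5 |
| winter run | 13 | 19.3 |
| winter run | 18 | 20.2 |

(readings scatter by 0.4 mM)

- order of the initial rate in [Xc], near the charge of the noon run, the rate being that where two percent of its Xa are Xp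
- order of the initial rate in [Xa], near the charge of the noon run, the rate being that where two percent of its Xa are Xp (one fixed amount of Xp, the same in the runs compared)
- Xp in the dawn run at 72 min, as a share of the Xa charged

- Overall: Xa -> Xp, with Xc as catalyst.
- Constant volume, constant temperature.
- An order is taken over about fifteen percent of the charge, up and down.

**Zero of scale.** A flask first order in Xa, with its Xc held constant over time, turns the same share of any Xa charge in a given time, so I took equal shares as my zero. I measured each flask by its budget: the natural logarithm of Xa charged over Xa still unturned at the last reading. The noon flask had 0.409. The dusk flask, with half the Xa, had 0.400, close to the noon value. The summer flask, with half the Xc, had 0.200, and the noon budget was twice that.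

**My reckoning.** I read this as Xc dying during the run, which is catalyst deactivation. The noon budget over its Xc charge came to 0.171 mM⁻¹, and this budget per amount of Xc charged was what I carried forward. Taken as the total for the dawn flask, it gave an estimated share of 33.6 %. So I left the charge unchanged and treated the long wait as a check, not as a way to gain yield.

**The forecast.** It gave orders of 1.05 in Xc and 1.07 in Xa, and 34.3 % for the dawn flask at 72 min, holding that “the catalyst appears to die first order”. Its share stood 0.70 percentage points above mine.

**The result.** The dawn flask gave 34.5 % at 72 min. Near the charge of the noon flask, the orders came to 1.1 in Xc and 1.1 in Xa.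

    Xc + Xa → Xp + Xc (32.70 M⁻¹ min⁻¹)
    Xc → Q (0.1854 min⁻¹)

In the dawn flask at 72 min, nearly all of the Xc had become Q, with 3.83 × 10⁻⁶ mM Xc remaining. Its budget was 0.423, against 0.410 from the carried figure. For the summer flask, with 1.20 mM Xc, the carried figure gave 22.2 mM Xp, and that flask read 21.8 mM at 18 min.

(The earlier runs and the new flask are calculated for an exercise.)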